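At early times the epsilon readings of substrate and target add up to 101% of the charge, but by 2.50 h they add up to 96.0%. That gap is small, and it is the thing I follow.

| setting | epsilon | grey | violet | teal |
|---|---|---|---|---|
| substrate | 1.1 M | 0.76 M | 0.76 M | 0.76 M |
| partner | 1.9 M | 1.90 M | 1.90 M | 1.90 M |
| temperature | 20 °C | 20 °C | 35 °C | 50 °C |
| remark | run made earlier |  |  |  |
| time |  | 12 h | 12 h | 12 h |

epsilon run (percent of the substrate charged)

| time / h | target / % | substrate / % |
|---|---|---|
| 0.200 | 13 | 88 |
| 0.333 | 20 | 82 |
| 0.500 | 29 | 70 |
| 0.833 | 40 | 61 |
| 1.33 | 53 | 46 |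
| 2.50 | 60 | 36 |

(each reading ± 2 percentage points)

- candidate steps: substrate + partner <-> target + released group; released group -> by-product carried off; target <-> isomer of the product; substrate <-> dormant form
- the earlier runs do not show what temperature does; that part of a forecast is a guess

1. the flask that comes out highest in amount of target, in percent of the substrate charged, or "all alike" when all lie within 1.5 percentage points (grey / violet / teal / all alike)
2. target at the end, in percent of the substrate charged, grey
3. target at the end, in percent of the substrate charged, violet
4. target at the end, in percent of the substrate charged, teal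

In grey, violet and teal substrate is the limiting reagent, so I write its balance in fractions of its charge:

target = 1 − substrate left − leak × time

At the last epsilon reading the gap gives 0.0160 h⁻¹. I call this the leak: the part of the charge that is neither substrate nor target, divided by the time. It is a reading, and a weak one. One scatter higher, it is 0.0273 h⁻¹.

Between the last two readings substrate falls at 0.210 h⁻¹. Carried on to 12 h, that leaves 4.92%, which I use for grey. I carry the epsilon leak over to grey as a constant, which makes this bracket an estimate and not a strict limit, taking the leak as read for the top and the higher leak for the bottom: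

above: 1 − 4.92% − 0.0160 h⁻¹ × 12 h = 75.9%

below: 1 − 4.92% − 0.0273 h⁻¹ × 12 h = 62.3%

The forecast says grey, with 80% for grey, which stands above my top, then 76% for violet and 64% for teal. On heat it guesses that “the side drains probably gain most”. I have no bracket for the hot flasks, since no earlier run shows temperature.

The flasks give 71.4% for grey, inside my bracket, 47.5% for violet and 68.1% for teal, so the highest is grey.

    substrate + partner ⇌ target + released group (K = 2.60, k = 0.00233 L mol⁻¹ s⁻¹, Ea = 81.0 kJ mol⁻¹, ΔH = 8.00 kJ mol⁻¹)
    released group → by-product carried off (k = 0.00101 s⁻¹, Ea = 86.0 kJ mol⁻¹)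
    target ⇌ isomer of the product (K = 0.467, k = 3.96 × 10⁻⁴ s⁻¹, Ea = 107 kJ mol⁻¹, ΔH = −46.0 kJ mol⁻¹)
    substrate ⇌ dormant form (K = 1.04, k = 1.30 × 10⁻⁴ s⁻¹, Ea = 98.0 kJ mol⁻¹, ΔH = −35.0 kJ mol⁻¹)
    (constants at 50 °C)

By the same balance, grey's leak over 12 h is 0.0180 h⁻¹, and violet's is 0.0436 h⁻¹. In violet, the half-life of target by the forward path to isomer of the product alone is 3.4 h at 0.213 h, short against the 12 h allowed. At the end of violet, with each step taken net, target is made at 0.390 of the rate at which it is used up, and isomer of the product stands at 49.5%.

(The runs are simulated on assumed constants; the scatter is artificial.)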